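The data stem from a simulated flask with made-up constants; noise was put on by code.

Which flask ends with the greatest share of target in target plus cross product, when each flask loses its second substrate either to cross product or to second product?

all flasks: starting material 0.80 M
- north-west: partner 0.50 equiv; second substrate 0.20 equiv; protic impurity 0.080 M; run made earlier
- north-east: partner 0.50 equiv; second substrate 0.20 equiv; protic impurity 0.11 M; run made earlier
- west: partner 0.50 equiv; second substrate 0.20 equiv; protic impurity 0.18 M; run made earlier
- eta: partner 0.500 equiv (fed, over 30 h); second substrate 0.200 equiv; protic impurity 0.0800 M; all else is in the flask from the start; the feed brings no volume worth counting; time 6.0 d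
- zeta: partner 0.500 equiv; second substrate 0.200 equiv (fed, over 3.0 h); protic impurity 0.0800 M; all else is in the flask from the start; the feed brings no volume worth counting; time 6.0 d
- alpha: partner 0.500 equiv; second substrate 0.200 equiv; protic impurity 0.0800 M; everything together at the start; time 6.0 d
- delta: partner 0.500 equiv; second substrate 0.200 equiv (fed, over 30 h); protic impurity 0.0800 M; all else is in the flask from the start; the feed brings no volume worth counting; time 6.0 d

| run | time / d | target / % | cross product / % |
|---|---|---|---|
| north-west | 0.417 | 19.9 | 4.2 |
| north-west | 1.25 | 21.4 | 5.7 |
| north-west | 2.50 | 18.7 | 5.5 |
| north-west | 4.00 | 17.7 | 6.7 |
| north-east | 0.625 | 18.7 | 7.6 |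
| north-east | 1.25 | 18.5 | 7.0 |
| north-east | 3.00 | 16.9 | 6.9 |
| north-east | 8.00 | 13.7 | 6.7 |
| west | 0.833 | 15.9 | 7.8 |
| west | 2.50 | 12.1 | 7.3 |
| west | 5.00 | 10.3 | 8.1 |
| west | 8.00 | 8.3 | 6.7 |

(standard deviation of a reading: 1 percentage point)

* the flask that comes out highest in share of target in target plus cross product, or "all alike" when all lie within 1.5 percentage points (eta / zeta / alpha / delta / all alike)
* share of target in target plus cross product at the end, eta
* share of target in target plus cross product at the end, zeta
* share of target in target plus cross product at the end, alpha
* share of target in target plus cross product at the end, delta

- percent here means starting material units held: one self-condensation product counts as two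
- what was read earlier has a scatter of 1 percentage point, one standard deviation
- what may be going on: partner + protic impurity -> quenched reagent; starting material + second substrate -> cross product; second substrate + partner -> second product; 2 starting material -> self-condensation product; starting material + partner <-> target

Cross product levels off early in the north-west run, so I treat the second substrate as split between those two products. From the last three north-west readings:

cross product 0.0477 M; second product 0.112 M; odds 0.425; partner less protic impurity 0.320 M

0.170 = odds ÷ (starting material ÷ free partner)

I carry this split factor, the odds of cross product per unit ratio of starting material to free partner, a selectivity factor. In powers of ten: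

log odds = −0.770 + log ratio, here 0.398

On the west charge it gives 7.64% cross product, and west reads about that.

Turned round: for delta to beat alpha, the ratio during dosing must stay under 2.50. At 0.417 d the north-west reading puts 0.159 M in target, and with my 0.112 M of second product that leaves about 0.0485 M free partner. On that balance starting material has to stand under 0.121 M, so self-condensation has to have taken about 0.472 M, with target and cross product counted. Target falls over days in all three runs, which I read as that drain, so I commit to delta.

In eta, the feed has delivered 0.0400 M of partner by 3.0 h, less than the 0.0800 M of protic impurity, while the second substrate stands in the flask from the start, so I put eta last.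

The forecast gives alpha, with 62%, 74%, 76% and 68% for eta, zeta, alpha and delta: “Alpha is the likely highest.”

The flasks give delta highest, with 41.9%, 70.8%, 71.0% and 74.2% in the same order.

    partner + protic impurity → quenched reagent (k = 2.61 M⁻¹ h⁻¹)
    starting material + second substrate → cross product (k = 0.666 M⁻¹ h⁻¹)
    second substrate + partner → second product (k = 3.22 M⁻¹ h⁻¹)
    2 starting material → self-condensation product (k = 0.209 M⁻¹ h⁻¹)
    starting material + partner ⇌ target (K = 44.0 M⁻¹, k = 0.420 M⁻¹ h⁻¹)

In delta, half of the self-condensation turnover is done by 0.103 d, earlier than the 0.777 d for second product. Dividing the final odds by the split factor gives an effective ratio of 2.35 for delta, 2.86 for alpha and 25.5 for eta.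

For a neighbour of delta with 0.300 equiv of partner, partner less protic impurity comes to 0.160 M. Delta's ratio scales to odds of 0.800, which means 8.89% cross product. That neighbour gives 10.6%, more than that, and a share of 39.2%.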